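| flask | substrate | reagent | other conformer | remark | time |
|---|---|---|---|---|---|
| epsilon | 0.13 M | 0.36 M | 0.10 M | run made earlier |  |
| alpha | 0.30 M | 0.36 M | 0.10 M | run made earlier |  |
| delta | 0.20 M | 0.36 M | 0.15 M | run made earlier |  |
| flask | 0.20 M | 0.360 M | 0.100 M |  | 40 min |

| run | time / min | isomer of the product / % | target / % |
|---|---|---|---|
| epsilon | 4.00 | 41.4 | 29.0 |
| epsilon | 8.00 | 45.4 | 34.9 |
| epsilon | 20.0 | 47.3 | 37.4 |
| epsilon | 50.0 | 47.2 | 38.6 |
| alpha | 4.00 | 24.5 | 34.2 |
| alpha | 8.00 | 28.2 | 39.3 |
| alpha | 20.0 | 31.4 | 42.7 |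
| alpha | 50.0 | 31.8 | 43.7 |
| delta | 6.00 | 41.9 | 29.4 |
| delta | 15.0 | 45.4 | 33.0 |
| delta | 30.0 | 46.3 | 33.7 |
| delta | 50.0 | 47.1 | 34.7 |

(each reading ± 0.3 percentage points)

- what was read earlier has a scatter of 0.3 percentage points, one standard deviation
- on the list of suspects stand: substrate + reagent -> target; substrate <-> dormant form; reagent + other conformer -> isomer of the product; substrate <-> other conformer

1. ratio of isomer of the product to target at 2.0 s
2. ratio of isomer of the product to target at 40 min

By 50.0 min the delta run holds 0.121 M of target and 0.165 M of isomer of the product, so reagent has fallen from 0.36 M to 0.0737 M, and the mean of these two ends, taken here as mean reagent, is 0.217 M.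

Two rates compete for substrate: capture by reagent, kB (k the second-order constant, B the reagent concentration), and diversion to dormant form or other conformer, d (a first-order constant). Both are first order in substrate, so target formed over substrate not captured reads roughly kB/d. Dividing by mean reagent gives the capture factor g = k/d, a selectivity factor per molar of reagent, read as 7.13 M⁻¹.

My own reckoning for the flask puts isomer of the product at 0.115 M, the conformer charge plus delta's excess. With delta's target as a first guess, mean reagent is 0.242 M, so gB is 1.72, target 0.127 M and the ratio 0.907 at 40 min.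

The forecast gives 1.5 (1 to 2.2) at 2.0 s and 0.9 (0.84 to 0.97) at 40 min, holding that “Isomer/target ratios therefore fall little with time”.

The flask gives 1.33 at 2.0 s and 0.915 at 40 min.

    substrate + reagent → target (k = 0.0162 M⁻¹ s⁻¹)
    substrate ⇌ dormant form (K = 27.0, k = 0.00174 s⁻¹)
    reagent + other conformer → isomer of the product (k = 0.0433 M⁻¹ s⁻¹)
    substrate ⇌ other conformer (K = 1.00, k = 6.25 × 10⁻⁴ s⁻¹)

The flask holds 42.2% of target at 40.0 min, against 42.2% reckoned from g. A neighbouring flask charged with 0.90 M of reagent has a mean reagent of 0.779 M by the same reckoning, so gB is 5.56 and target comes to 56.5%. Its simulated target is 57.1%, its isomer of the product 35.7%, and its ratio at 40.0 min is 0.625.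

The readings were generated by integration for an exercise, and the scatter is random.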